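**Ratio first.** At the first reading the delta run has made 3.97 times the product of the eta run. That ratio is the way into what the flask does with its coupling partner, the limiting reagent in delta.

| setting | delta | eta | alpha | theta | beta |
|---|---|---|---|---|---|
| starting material | 80.0 mM | 40.0 mM | 80.0 mM | 120 mM | 80.0 mM |
| coupling partner | 64.0 mM | 24.0 mM | 64.0 mM | 64.0 mM | 130 mM |
| free catalyst | 8.00 mM | 8.00 mM | 8.00 mM | 8.00 mM | 24.0 mM |
| product |  |  | 24.0 mM |  |  |
| time |  |  |  |  | 13 h |

| delta run: time / h | delta run: [product] / mM | eta run: time / h | eta run: [product] / mM | alpha run: time / h | alpha run: [product] / mM | theta run: time / h | theta run: [product] / mM |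
|---|---|---|---|---|---|---|---|
| 2.2 | 12.7 | 2.2 | 3.2 | 2.2 | 35.2 | 2.2 | 17.3 |
| 4.3 | 20.1 | 4.3 | 5.5 | 4.3 | 43.9 | 4.3 | 27.2 |
| 6.5 | 25.1 | 6.5 | 7.5 | 6.5 | 49.7 | 6.5 | 33.9 |
| 8.7 | 29.2 | 8.7 | 8.2 | 8.7 | 54.1 | 8.7 | 40.0 |
| 11 | 33.7 | 11 | 9.1 | 11 | 57.3 | 11 | 44.4 |
| 13 | 36.3 | 13 | 9.1 | 13 | 59.3 | 13 | 46.7 |

(each reading ± 0.6 mM)

- Overall: starting material + coupling partner -> product, with free catalyst as catalyst.
- Constant volume, constant temperature.
- What is held in complexes is read along with the free species.
- "The second partner" is coupling partner.
- An order is taken over about fifteen percent of the charge, up and down.

1. the exponent of [coupling partner] in the starting rate at the charge of the delta run (at the point where two percent of the starting material have become product)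
2. the exponent of [starting material] in the starting rate at the charge of the delta run (at the point where two percent of the starting material have become product) (one fixed amount of product, the same in the runs compared)
3. the eta run starts with 40.0 mM less of starting material and of coupling partner than the delta run, and with no product. Compared where both hold the same amount of starting material, once fifteen percent of what the eta run was charged with has turned into product, is the eta run faster, slower or alike (within a tenth)?
4. product in the beta run at 13 h, as a share of the starting material charged

**Plain case.** The zero of the scale is a rate of first order in both species, which gives a ratio of 5.33. The reading is lower, so at least one exponent is below one.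

**Starting material.** The theta run over the delta run reads 1.36 at the first reading, against a charge ratio of 1.50. The theta run has by then also spent more coupling partner, which pulls its rate down, so this reckoning takes the exponent of starting material as one.

**Partner exponent.** The partner exponent is the power of the partner's charge ratio that accounts for the delta-to-eta rate ratio once starting material is divided out; one means that the partner counts in full. The first readings give 0.699.

**Weak link.** That figure hangs on one eta reading whose scatter is 18.7% of its value. Summing the first two readings in each run cuts this to 9.75%. The ratio becomes 3.77, and the exponent to commit to is 0.646.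

**Forecast.** The forecast gives 0.85 for the partner, above this reckoning, and 0.9 for starting material. It calls the eta run faster and puts the beta run at 92%, saying “I assume first order in catalyst, though this is untested”.

**Result.** The flask gives 0.61 for the partner and 1.0 for starting material. The eta run is faster, and the beta run reaches 87.7%.

    free catalyst + starting material + coupling partner → product + free catalyst (302.4 M⁻² h⁻¹)
    free catalyst + coupling partner ⇌ idle catalyst-reagent complex, settled at all times (13.00 M⁻¹)
    2 free catalyst → 2 spent catalyst (10.51 M⁻¹ h⁻¹)

**Where they part.** The forecast's partner exponent is 1.39 times the flask's. Free catalyst pairs with coupling partner into idle catalyst-reagent complex, and the delta run without that pairing gives 1.0 instead of 0.61. From the delta run to the beta run the partner charge ratio is 2.03, and exponent 0.646 reckons from it a rate gain of 1.58 per catalyst charged. The pairing constant reckons a smaller gain of 1.38, so the exponent does not carry that far up the partner scale. Yet the pairing is not what holds the beta run short: its product is 87.7% with the pairing and 89.5% without.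

The data are calculated for an exercise, noise included.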